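**Retrosynthetic overview**

1. Sauriol A ⇐ (2S,3S)-1,4-diaryl-2,3-dimethylbutane-1,4-dione 11 (aryl = 3,4-bis(benzyloxy)-5-methoxyphenyl): one global hydrogenolysis turns both ArC=O into ArCH2 and frees the four phenols.
2. 11 ⇐ bis-SAMP-hydrazone 10 ⇐ central C2–C3 bond by oxidative homocoupling of two identical chiral lithium azaenolates. One α-carbon is oxidised to an α-radical/enolonium-type electrophile and bonds to the α-carbon of the second unit, so two normally nucleophilic carbons are joined and both stereocentres are set at once.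
3. Hydrazone 8 ⇐ aryl ethyl ketone 6 ⇐ aldehyde 3 + EtMgBr (addition, then oxidation in the same flask) ⇐ 5-hydroxyvanillin 1 + benzyl bromide 2.
4. No ring is formed; both benzene rings are bought with 1.

Assumption: the coupling in step 4 is taken to follow the facial sense of SAMP-hydrazone alkylations (S at the new centres here); if experiment showed the opposite sense, RAMP would replace SAMP with no other change.

**Route**

Step 1
Reactants: 1 3,4-dihydroxy-5-methoxybenzaldehyde (5-hydroxyvanillin); 2 benzyl bromide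
Product: 3 3,4-bis(benzyloxy)-5-methoxybenzaldehyde
Conditions: BnBr (2.3 equiv), K2CO3, DMF, 60 °C
Reagents that add atoms: benzyl bromide, BrCc1ccccc1
Why: Williamson ether synthesis of both phenoxides with a reactive benzylic bromide; benzyl ethers survive the Grignard, LDA and CuCl2 steps and are removed in the final hydrogenolysis.

Step 2
Reactants: 3 3,4-bis(benzyloxy)-5-methoxybenzaldehyde; 4 ethylmagnesium bromide
Product: 6 1-[3,4-bis(benzyloxy)-5-methoxyphenyl]propan-1-one, via bromomagnesium alkoxide 5 (not isolated)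
Conditions: EtMgBr (1.1 equiv), THF, 0 °C; then 1,1'-(azodicarbonyl)dipiperidine (1.3 equiv), rt; aqueous work-up
Reagents that add atoms: ethylmagnesium bromide, CC[Mg]Br
Why: Grignard addition gives the bromomagnesium alkoxide, which is oxidised in the same flask by hydride transfer to the azo acceptor (Mukaiyama oxidation of alkoxymagnesium halides), so the aryl ethyl ketone is reached in one operation and the carbinol stereocentre is only transient.

Step 3
Reactants: 6 1-[3,4-bis(benzyloxy)-5-methoxyphenyl]propan-1-one; 7 (S)-1-amino-2-(methoxymethyl)pyrrolidine (SAMP)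
Product: 8 (E)-1-[3,4-bis(benzyloxy)-5-methoxyphenyl]-N-[(2S)-2-(methoxymethyl)pyrrolidin-1-yl]propan-1-imine (SAMP hydrazone of 6)
Conditions: SAMP (1.3 equiv), cat. TsOH·H2O, toluene, reflux, Dean–Stark
Reagents that add atoms: (S)-1-amino-2-(methoxymethyl)pyrrolidine (SAMP), COC[C@@H]1CCCN1N
Why: Acid-catalysed hydrazone condensation driven by azeotropic removal of water; the auxiliary stereocentre is untouched, and only the ethyl group carries α-hydrogens, so the later deprotonation is regiochemically unambiguous.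

Step 4
Reactants: 8 SAMP hydrazone of 6 (two molecules)
Product: 10 (2S,3S)-1,4-bis[3,4-bis(benzyloxy)-5-methoxyphenyl]-2,3-dimethylbutane-1,4-dione bis-SAMP hydrazone (both C=N bonds E and each carrying N-[(2S)-2-(methoxymethyl)pyrrolidin-1-yl]), via lithium azaenolate 9 (not isolated)
Conditions: LDA (1.05 equiv), THF, 0 °C, 4 h; then CuCl2 (1.1 equiv) in DMF, −78 to −30 °C; aq. NH3/NH4Cl work-up; chromatography
Reagents that add atoms: none
Why: Proposed new method: LDA gives the OMe-chelated lithium azaenolate 9 (E about C=C, Z about C–N), and one-electron oxidation by CuCl2 (divalent copper, reduced to monovalent CuCl) converts the normally nucleophilic α-carbon of one unit into an electrophilic α-hydrazonyl (enolonium-type) radical that bonds to the α-carbon of a second azaenolate; each unit is expected to bond through the face that alkyl halides take in SAMP-hydrazone alkylations (the S sense for this substituent pattern), which favours the like (2S,3S) dimer, while any mismatched pairing ends up in the chromatographically separable unlike diastereomer so that the enantiomeric purity of 10 is amplified; the closest known reaction types are the CuCl2-mediated oxidative dimerisation of ketone lithium enolates to 1,4-diketones, the oxidative homocoupling of chiral N-acyloxazolidinone enolates and the Enders SAMP-hydrazone α-alkylation.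

Step 5
Reactants: 10 bis-SAMP hydrazone
Product: 11 (2S,3S)-1,4-bis[3,4-bis(benzyloxy)-5-methoxyphenyl]-2,3-dimethylbutane-1,4-dione
Conditions: sat. aq. oxalic acid, Et2O/THF, 0 °C to rt
Reagents that add atoms: water, O
Why: Two-phase oxalic acid hydrolysis of SAMP hydrazones releases the ketone and takes the auxiliary into the water layer as its oxalate; this mild hydrolysis is known not to epimerise α-stereocentres, so C2 and C3 stay (S,S).

Step 6
Reactants: 11 (2S,3S)-1,4-bis[3,4-bis(benzyloxy)-5-methoxyphenyl]-2,3-dimethylbutane-1,4-dione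
Product: 14 Sauriol A (5,5'-[(2R,3R)-2,3-dimethylbutane-1,4-diyl]bis(3-methoxybenzene-1,2-diol)), via tetraphenol diketone 12 (not isolated), via tetraphenol diol 13 (not isolated)
Conditions: H2 (4 atm), 10% Pd/C, AcOH/EtOAc, 45 °C
Reagents that add atoms: none
Why: Catalytic hydrogenolysis removes the four O-benzyl groups and reduces each electron-rich aryl ketone through the benzylic alcohol to CH2 (helped by the para-hydroxy group); C2 and C3 are not touched, and their descriptors change from S to R only because C(=O)Ar outranks the neighbouring CH whereas CH2Ar does not.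

**Compound list**

1 | 3,4-dihydroxy-5-methoxybenzaldehyde (5-hydroxyvanillin) | COc1cc(C=O)cc(O)c1O | starting material
2 | benzyl bromide | BrCc1ccccc1 | starting material
3 | 3,4-bis(benzyloxy)-5-methoxybenzaldehyde | COc1cc(C=O)cc(OCc2ccccc2)c1OCc1ccccc1 | intermediate
4 | ethylmagnesium bromide | CC[Mg]Br | starting material
5 | bromomagnesium 1-[3,4-bis(benzyloxy)-5-methoxyphenyl]propan-1-olate (racemic, not isolated) | CCC(O[Mg]Br)c1cc(OC)c(OCc2ccccc2)c(OCc2ccccc2)c1 | intermediate
6 | 1-[3,4-bis(benzyloxy)-5-methoxyphenyl]propan-1-one | CCC(=O)c1cc(OC)c(OCc2ccccc2)c(OCc2ccccc2)c1 | intermediate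
7 | (S)-1-amino-2-(methoxymethyl)pyrrolidine (SAMP) | COC[C@@H]1CCCN1N | starting material
8 | (E)-1-[3,4-bis(benzyloxy)-5-methoxyphenyl]-N-[(2S)-2-(methoxymethyl)pyrrolidin-1-yl]propan-1-imine | CC/C(=N\N1CCC[C@H]1COC)c1cc(OC)c(OCc2ccccc2)c(OCc2ccccc2)c1 | intermediate
9 | lithium azaenolate of 8 (E about C=C, methyl trans to N; not isolated) | C/C=C(/N([Li])N1CCC[C@H]1COC)c1cc(OC)c(OCc2ccccc2)c(OCc2ccccc2)c1 | intermediate
10 | (2S,3S)-1,4-bis[3,4-bis(benzyloxy)-5-methoxyphenyl]-2,3-dimethylbutane-1,4-dione bis-SAMP hydrazone | COc1cc(/C(=N/N2CCC[C@H]2COC)[C@@H](C)[C@H](C)/C(=N\N2CCC[C@H]2COC)c2cc(OCc3ccccc3)c(OCc3ccccc3)c(OC)c2)cc(OCc2ccccc2)c1OCc1ccccc1 | intermediate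
11 | (2S,3S)-1,4-bis[3,4-bis(benzyloxy)-5-methoxyphenyl]-2,3-dimethylbutane-1,4-dione | COc1cc(C(=O)[C@@H](C)[C@H](C)C(=O)c2cc(OCc3ccccc3)c(OCc3ccccc3)c(OC)c2)cc(OCc2ccccc2)c1OCc1ccccc1 | intermediate
12 | (2S,3S)-1,4-bis(3,4-dihydroxy-5-methoxyphenyl)-2,3-dimethylbutane-1,4-dione (not isolated) | COc1cc(C(=O)[C@@H](C)[C@H](C)C(=O)c2cc(O)c(O)c(OC)c2)cc(O)c1O | intermediate
13 | (2S,3S)-1,4-bis(3,4-dihydroxy-5-methoxyphenyl)-2,3-dimethylbutane-1,4-diol (carbinol epimers, not isolated) | COc1cc(C(O)[C@@H](C)[C@H](C)C(O)c2cc(O)c(O)c(OC)c2)cc(O)c1O | intermediate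
14 | Sauriol A, 5,5'-[(2R,3R)-2,3-dimethylbutane-1,4-diyl]bis(3-methoxybenzene-1,2-diol) | COc1cc(C[C@@H](C)[C@H](C)Cc2cc(O)c(O)c(OC)c2)cc(O)c1O | target

**Step count**

Total steps: 6. Longest linear sequence: 6 steps (1 → 3 → 6 → 8 → 10 → 11 → 14).

**Three steps most likely to fail, with fallbacks**

Step 4 (oxidative homocoupling) is the riskiest. It joins two carbons that both become tertiary, is untested on this substrate, and could give low conversion, α-chlorination or too much of the unlike dimer. The fallback sets out from aldehyde 3 and comes back to the route at target 14, moving the carbonyl groups to the future methyl carbons and using a chiral imide enolate in the coupling. Reductive Knoevenagel alkylation of Meldrum's acid with 3 in HCO2H/Et3N gives 5-[3,4-bis(benzyloxy)-5-methoxybenzyl]-2,2-dimethyl-1,3-dioxane-4,6-dione F1. On continued heating at 95 °C and aqueous acid work-up this hydrolyses and decarboxylates in the same flask to 3-[3,4-bis(benzyloxy)-5-methoxyphenyl]propanoic acid F2. Mixed-anhydride acylation (PivCl, Et3N, then (4S)-4-benzyl-1,3-oxazolidin-2-one and LiCl, THF) gives (4S)-4-benzyl-3-{3-[3,4-bis(benzyloxy)-5-methoxyphenyl]propanoyl}-1,3-oxazolidin-2-one F3. Oxidative homocoupling of its enolate (LDA, then TiCl4, THF, −78 °C to rt) gives (2R,3R)-1,4-bis[(4S)-4-benzyl-2-oxo-1,3-oxazolidin-3-yl]-2,3-bis[3,4-bis(benzyloxy)-5-methoxybenzyl]butane-1,4-dione F4, with the usual Evans facial bias setting both centres. LiBH4 (THF/MeOH, 0 °C) removes the auxiliaries to give (2R,3R)-2,3-bis[3,4-bis(benzyloxy)-5-methoxybenzyl]butane-1,4-diol F5. MsCl/Et3N (CH2Cl2, −20 °C) gives (2R,3R)-2,3-bis[3,4-bis(benzyloxy)-5-methoxybenzyl]butane-1,4-diyl dimethanesulfonate F6. LiAlH4 (THF, reflux) reduces both mesylates to methyl groups, giving 1,1'-[(2R,3R)-2,3-dimethylbutane-1,4-diyl]bis[3,4-bis(benzyloxy)-5-methoxybenzene] F7. Hydrogenolysis (H2, 10% Pd/C, EtOAc/MeOH) then gives 14.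

Step 5 (hydrazone cleavage) may stall, because the two C=N bonds are hindered and conjugated, or the acid may epimerise the α-centres or close the 1,4-diketone to a furan. The fallback sets out from 10 and comes back at 11, activating the hydrazone by quaternisation instead of hydrolysing it directly. Exhaustive N-methylation with MeI (neat, 60 °C) gives (2S,3S)-1,4-bis[3,4-bis(benzyloxy)-5-methoxyphenyl]-2,3-dimethylbutane-1,4-dione bis[(2S)-2-(methoxymethyl)-1-methylpyrrolidinium-1-ylimine] diiodide F8. Its activated C=N bonds hydrolyse quickly in a two-phase 2 N HCl/Et2O system at rt, and the diketone 11 is drawn into the organic layer as it forms.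

Step 6 (global hydrogenolysis) may stop at the benzylic alcohols, or the enolisable diketone may epimerise or cyclise in warm acetic acid before it is reduced. The fallback sets out from 11 and comes back at 14, removing the carbonyl groups by hydride before any acid is present. NaBH4 (MeOH/THF, 0 °C) gives (2S,3S)-1,4-bis[3,4-bis(benzyloxy)-5-methoxyphenyl]-2,3-dimethylbutane-1,4-diol F9 as a mixture of carbinol epimers, with C2 and C3 now fixed. Hydrogenolysis (H2, Pd(OH)2/C, MeOH/EtOAc, trace HCl) then cleaves the four O-benzyl and two benzylic C–OH bonds, passing through the tetraphenol diol 13 to 14.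

**Further compounds**

F1 | step 4 | 5-[3,4-bis(benzyloxy)-5-methoxybenzyl]-2,2-dimethyl-1,3-dioxane-4,6-dione | CC1(C)OC(=O)C(Cc2cc(OC)c(OCc3ccccc3)c(OCc3ccccc3)c2)C(=O)O1
F2 | step 4 | 3-[3,4-bis(benzyloxy)-5-methoxyphenyl]propanoic acid | OC(=O)CCc1cc(OC)c(OCc2ccccc2)c(OCc2ccccc2)c1
F3 | step 4 | (4S)-4-benzyl-3-{3-[3,4-bis(benzyloxy)-5-methoxyphenyl]propanoyl}-1,3-oxazolidin-2-one | O=C(CCc1cc(OC)c(OCc2ccccc2)c(OCc2ccccc2)c1)N1[C@@H](Cc2ccccc2)COC1=O
F4 | step 4 | (2R,3R)-1,4-bis[(4S)-4-benzyl-2-oxo-1,3-oxazolidin-3-yl]-2,3-bis[3,4-bis(benzyloxy)-5-methoxybenzyl]butane-1,4-dione | O=C([C@H](Cc1cc(OC)c(OCc2ccccc2)c(OCc2ccccc2)c1)[C@@H](Cc1cc(OC)c(OCc2ccccc2)c(OCc2ccccc2)c1)C(=O)N1[C@@H](Cc2ccccc2)COC1=O)N1[C@@H](Cc2ccccc2)COC1=O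
F5 | step 4 | (2R,3R)-2,3-bis[3,4-bis(benzyloxy)-5-methoxybenzyl]butane-1,4-diol | OC[C@H](Cc1cc(OC)c(OCc2ccccc2)c(OCc2ccccc2)c1)[C@@H](Cc1cc(OC)c(OCc2ccccc2)c(OCc2ccccc2)c1)CO
F6 | step 4 | (2R,3R)-2,3-bis[3,4-bis(benzyloxy)-5-methoxybenzyl]butane-1,4-diyl dimethanesulfonate | CS(=O)(=O)OC[C@H](Cc1cc(OC)c(OCc2ccccc2)c(OCc2ccccc2)c1)[C@@H](Cc1cc(OC)c(OCc2ccccc2)c(OCc2ccccc2)c1)COS(C)(=O)=O
F7 | step 4 | 1,1'-[(2R,3R)-2,3-dimethylbutane-1,4-diyl]bis[3,4-bis(benzyloxy)-5-methoxybenzene] (tetra-O-benzyl sauriol A) | COc1cc(C[C@@H](C)[C@H](C)Cc2cc(OCc3ccccc3)c(OCc3ccccc3)c(OC)c2)cc(OCc2ccccc2)c1OCc1ccccc1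
F8 | step 5 | (2S,3S)-1,4-bis[3,4-bis(benzyloxy)-5-methoxyphenyl]-2,3-dimethylbutane-1,4-dione bis[(2S)-2-(methoxymethyl)-1-methylpyrrolidinium-1-ylimine] diiodide | COc1cc(/C(=N/[N+]2(C)CCC[C@H]2COC)[C@@H](C)[C@H](C)/C(=N\[N+]2(C)CCC[C@H]2COC)c2cc(OCc3ccccc3)c(OCc3ccccc3)c(OC)c2)cc(OCc2ccccc2)c1OCc1ccccc1.[I-].[I-]
F9 | step 6 | (2S,3S)-1,4-bis[3,4-bis(benzyloxy)-5-methoxyphenyl]-2,3-dimethylbutane-1,4-diol | COc1cc(C(O)[C@@H](C)[C@H](C)C(O)c2cc(OCc3ccccc3)c(OCc3ccccc3)c(OC)c2)cc(OCc2ccccc2)c1OCc1ccccc1
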